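Assumption: the SMILES is taken literally, so the target is the 4a,8a-cis-fused octalin (1R,4aR,7S,8aS) with a 3R side chain and a Z (angelate) ester; naphthalene locants are used throughout (C1 carries the side chain, C7 the oxygen, C8a the angular methyl).

**Retrosynthetic overview**
1. Target ⇒ acylation of the 7-hydroxy acid with angelic anhydride (last bond, Z geometry kept); the equatorial 7S alcohol ⇒ dissolving-metal reduction of the 7-ketone, which also frees the acid from its benzyl ester.
2. 7-Ketone ⇒ 1,2-carbonyl transposition of the 8-ketone through its enol triflate; the 8-carbonyl is the group that activates the dienophile.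
3. 8-Keto cis-octalin ⇒ endo, "ortho" catalytic asymmetric Diels–Alder of 2,4,4-trimethylcyclohex-2-enone with an (E)-1,2-dialkyl diene carrying the whole side chain; C1, C4a and C8a are set together.
4. Diene ⇒ citral by organocatalytic transfer hydrogenation (side-chain C3, the first stereocentre), oxidative esterification, cross-metathesis with methacrolein and Wittig methylenation.
5. Ring order: ring A first (annulation of isobutyraldehyde with ethyl vinyl ketone), ring B second ([4+2]).

**Route**

Step 1
Reactants: 1 citral (commercial E/Z mixture of 3,7-dimethylocta-2,6-dienal)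
Product: 2 (R)-citronellal, (3R)-3,7-dimethyloct-6-enal
Conditions: morpholinium salt of (R)-TRIP (3,3′-bis(2,4,6-triisopropylphenyl)-BINOL hydrogen phosphate, 20 mol %), Hantzsch ester (diethyl 2,6-dimethyl-1,4-dihydropyridine-3,5-dicarboxylate, 1.1 equiv), THF, 50 °C
Reagents that add atoms: none
Why: Organocatalytic asymmetric transfer hydrogenation by iminium catalysis with a chiral counteranion: the morpholinium iminium ion of 1 is paired with the chiral phosphate, which directs hydride transfer from the Hantzsch ester to one face of C3, and because the E and Z iminium ions interconvert both isomers of 1 converge on the 3R aldehyde (about 95:5 er expected; the antipodal acid is used if the sense were opposite).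

Step 2
Reactants: 2 (R)-citronellal
Product: 3 benzyl (3R)-3,7-dimethyloct-6-enoate
Conditions: 1,4-dimethyl-1,2,4-triazolium iodide (5 mol %), DBU (1.1 equiv), 3,3′,5,5′-tetra-tert-butyldiphenoquinone (1.05 equiv), BnOH (1.5 equiv), THF, rt
Reagents that add atoms: benzyl alcohol, OCc1ccccc1
Why: N-heterocyclic carbene-catalysed oxidative esterification: the Breslow intermediate is oxidised by the quinone to an acyl azolium that acylates benzyl alcohol, and the β-stereocentre is not touched.

Step 3
Reactants: 3 benzyl (3R)-3,7-dimethyloct-6-enoate; 4 methacrolein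
Product: 5 benzyl (3R,6E)-3,7-dimethyl-8-oxooct-6-enoate
Conditions: second-generation Hoveyda–Grubbs catalyst (5 mol %), 4 in fivefold excess, CH2Cl2, 40 °C
Reagents that add atoms: none
Why: Olefin cross-metathesis of the prenyl-type terminus with methacrolein, driven by loss of 2-methylpropene, gives the conjugated trisubstituted enal as the thermodynamically favoured E isomer, and the product enal is inert to further metathesis.

Step 4
Reactants: 5 benzyl (3R,6E)-3,7-dimethyl-8-oxooct-6-enoate
Product: 6 benzyl (3R,6E)-3,7-dimethylnona-6,8-dienoate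
Conditions: Ph3PCH3Br (1.3 equiv), KOt-Bu (1.2 equiv), THF, 0 °C; then 5, −78 → 0 °C
Reagents that add atoms: methyltriphenylphosphonium bromide (used as its ylide), C[P+](c1ccccc1)(c1ccccc1)c1ccccc1.[Br-]
Why: Wittig methylenation of the aldehyde (the ester is unreactive to the ylide at low temperature) gives the 1,3-diene, and the E geometry of the trisubstituted alkene is carried over unchanged.

Step 5
Reactants: 7 isobutyraldehyde; 8 ethyl vinyl ketone (pent-1-en-3-one)
Product: 10 2,4,4-trimethylcyclohex-2-en-1-one, via keto aldehyde 9 (not isolated)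
Conditions: H2SO4 (cat.), toluene, 110 °C, Dean–Stark
Reagents that add atoms: none
Why: Robinson-type annulation: acid-catalysed Michael addition of the enol of 7 to 8 gives 2,2-dimethyl-5-oxoheptanal, whose ethyl ketone CH2 condenses onto the aldehyde (intramolecular aldol condensation) to close ring A.

Step 6
Reactants: 6 benzyl (3R,6E)-3,7-dimethylnona-6,8-dienoate; 10 2,4,4-trimethylcyclohex-2-en-1-one
Product: 11 benzyl (3R)-3-methyl-5-[(1R,4aR,8aS)-2,5,5,8a-tetramethyl-8-oxo-1,4,4a,5,6,7,8,8a-octahydronaphthalen-1-yl]pentanoate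
Conditions: IDPi (confined BINOL-derived imidodiphosphorimidate Brønsted acid, 5 mol %), CH2Cl2, 4 Å MS, −40 → −20 °C
Reagents that add atoms: none
Why: Proposed new method: an asymmetric Diels–Alder reaction under confined chiral Brønsted acid (ion-pair) catalysis, a pure addition of one molecule of 6 to one molecule of 10 in which every atom of both partners is kept in 11, in which the IDPi acid protonates the carbonyl of 10 to a hydroxyallyl cation held inside the chiral anion, the CH2 terminus (C9) of 6 attacks the neopentyl β-carbon C3 of 10 and the substituted terminus (C6) closes onto C2 ("ortho" orientation, concerted but asynchronous), ring A lies endo under the diene so that the side chain ends up cis to the carbonyl carbon and trans to the angular methyl while the cis alkene of 10 gives the cis ring fusion, and the catalyst enantiomer is the one whose anion covers the Si face so that the diene adds to the Re face at C2 and C3 of 10, which sets 1R,4aR,8aS in one step; the closest known reaction types are IDPi-catalysed Diels–Alder reactions of cyclohexadienones with cyclopentadiene and Lewis acid (AlCl3 or oxazaborolidinium) Diels–Alder reactions of 2-alkylcyclohex-2-enones with acyclic dienes, and new here is a trisubstituted β-neopentyl cyclic enone combined with an acyclic 1,2-dialkyl diene under anion control (a confined anion is chosen because an α-methyl enone offers no α-C–H or formyl C–H contact to a boron catalyst).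

Step 7
Reactants: 11 benzyl (3R)-3-methyl-5-[(1R,4aR,8aS)-2,5,5,8a-tetramethyl-8-oxo-1,4,4a,5,6,7,8,8a-octahydronaphthalen-1-yl]pentanoate
Product: 13 benzyl (3R)-3-methyl-5-[(1R,4aR,8aS)-2,5,5,8a-tetramethyl-8-(trifluoromethylsulfonyloxy)-1,4,4a,5,6,8a-hexahydronaphthalen-1-yl]pentanoate, via potassium enolate 12 (not isolated)
Conditions: KN(SiMe3)2 (1.1 equiv), THF, −78 °C; PhNTf2 (1.2 equiv), −78 → 0 °C
Reagents that add atoms: N-phenylbis(trifluoromethanesulfonimide), O=S(=O)(N(c1ccccc1)S(=O)(=O)C(F)(F)F)C(F)(F)F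
Why: Enol triflate formation by kinetic enolisation and O-sulfonylation: the ketone can only enolise towards C7 because C8a is quaternary, the ester is several pKa units less acidic, and no stereocentre is α to the carbonyl on the enolisable side.

Step 8
Reactants: 13 benzyl (3R)-3-methyl-5-[(1R,4aR,8aS)-2,5,5,8a-tetramethyl-8-(trifluoromethylsulfonyloxy)-1,4,4a,5,6,8a-hexahydronaphthalen-1-yl]pentanoate
Product: 15 benzyl (3R)-3-methyl-5-[(1R,4aR,8aS)-2,5,5,8a-tetramethyl-7-oxo-1,4,4a,5,6,7,8,8a-octahydronaphthalen-1-yl]pentanoate, via morpholine enamine 14 (not isolated)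
Conditions: Pd(OAc)2 (10 mol %), P(2-furyl)3 (25 mol %), norbornene cocatalyst (5-norbornene-2-carboxamide type, 50 mol %), morpholin-4-yl benzoate (1.5 equiv), i-PrOH (3 equiv), Cs2CO3 (2.5 equiv), 1,4-dioxane, 100 °C; then 1 M HCl, THF, rt
Reagents that add atoms: water, O (the new carbonyl oxygen); morpholin-4-yl benzoate, O=C(ON1CCOCC1)c1ccccc1 (its morpholine ring is in 14 only)
Why: 1,2-Carbonyl transposition by palladium/norbornene cooperative (Catellani-type) catalysis: oxidative addition of the alkenyl triflate, norbornene insertion, palladation of the vinylic C7–H, C–N bond formation with the N–O electrophile, norbornene extrusion and ipso hydride termination (hydride from i-PrOH) give the C7 enamine, which is hydrolysed to the 7-ketone without touching any stereocentre.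

Step 9
Reactants: 15 benzyl (3R)-3-methyl-5-[(1R,4aR,8aS)-2,5,5,8a-tetramethyl-7-oxo-1,4,4a,5,6,7,8,8a-octahydronaphthalen-1-yl]pentanoate
Product: 16 (3R)-5-[(1R,4aR,7S,8aS)-7-hydroxy-2,5,5,8a-tetramethyl-1,4,4a,5,6,7,8,8a-octahydronaphthalen-1-yl]-3-methylpentanoic acid
Conditions: Li (8 equiv), NH3(l)/THF, t-BuOH (3 equiv), −78 °C; then NH4Cl
Reagents that add atoms: none
Why: Dissolving-metal (Birch-type) reduction: the ketone is reduced through its ketyl to the thermodynamically favoured equatorial alcohol, which is trans to the angular methyl (7S) because the 7-epimer would be 1,3-diaxial to both the C8a methyl and the axial C5 methyl, and in the same operation the benzyl ester is cleaved reductively to the carboxylate while the isolated trisubstituted alkene is inert.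

Step 10
Reactants: 16 (3R)-5-[(1R,4aR,7S,8aS)-7-hydroxy-2,5,5,8a-tetramethyl-1,4,4a,5,6,7,8,8a-octahydronaphthalen-1-yl]-3-methylpentanoic acid; 17 angelic anhydride, (2Z)-2-methylbut-2-enoic anhydride
Product: 19 (3R)-3-methyl-5-[(1R,4aR,7S,8aS)-2,5,5,8a-tetramethyl-7-{[(2Z)-2-methylbut-2-enoyl]oxy}-1,4,4a,5,6,7,8,8a-octahydronaphthalen-1-yl]pentanoic acid, via dilithium salt 18 (not isolated)
Conditions: LiN(SiMe3)2 (2.1 equiv), THF, −78 °C; 17 in slight excess, −78 → −20 °C; then 1 M HCl
Reagents that add atoms: none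
Why: Alkoxide acylation by an anhydride: in the dianion the alkoxide is far more nucleophilic than the lithium carboxylate and is acylated selectively at low temperature, and without a nucleophilic catalyst or heat the Z (angelate) geometry is not isomerised to the E (tiglate) form; the configuration at C7 is retained.

**Compound list**
1 | citral, (2E/2Z)-3,7-dimethylocta-2,6-dienal | CC(C)=CCCC(C)=CC=O | starting material
2 | (R)-citronellal, (3R)-3,7-dimethyloct-6-enal | O=CC[C@H](C)CCC=C(C)C | intermediate
3 | benzyl (3R)-3,7-dimethyloct-6-enoate | O=C(OCc1ccccc1)C[C@H](C)CCC=C(C)C | intermediate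
4 | methacrolein, 2-methylprop-2-enal | CC(=C)C=O | starting material
5 | benzyl (3R,6E)-3,7-dimethyl-8-oxooct-6-enoate | O=C(OCc1ccccc1)C[C@H](C)CC/C=C(\C)C=O | intermediate
6 | benzyl (3R,6E)-3,7-dimethylnona-6,8-dienoate | O=C(OCc1ccccc1)C[C@H](C)CC/C=C(\C)C=C | intermediate
7 | isobutyraldehyde, 2-methylpropanal | CC(C)C=O | starting material
8 | ethyl vinyl ketone, pent-1-en-3-one | CCC(=O)C=C | starting material
9 | 2,2-dimethyl-5-oxoheptanal (not isolated) | CCC(=O)CCC(C)(C)C=O | intermediate
10 | 2,4,4-trimethylcyclohex-2-en-1-one | CC1=CC(C)(C)CCC1=O | intermediate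
11 | benzyl (3R)-3-methyl-5-[(1R,4aR,8aS)-2,5,5,8a-tetramethyl-8-oxo-1,4,4a,5,6,7,8,8a-octahydronaphthalen-1-yl]pentanoate | O=C1CCC(C)(C)[C@H]2CC=C(C)[C@@H](CC[C@@H](C)CC(=O)OCc3ccccc3)[C@@]12C | intermediate
12 | potassium enolate of 11 (O–K on C8, C7=C8 double bond, other centres as in 11; not isolated) | [K+].[O-]C1=CCC(C)(C)[C@H]2CC=C(C)[C@@H](CC[C@@H](C)CC(=O)OCc3ccccc3)[C@@]12C | intermediate
13 | benzyl (3R)-3-methyl-5-[(1R,4aR,8aS)-2,5,5,8a-tetramethyl-8-(trifluoromethylsulfonyloxy)-1,4,4a,5,6,8a-hexahydronaphthalen-1-yl]pentanoate | FC(F)(F)S(=O)(=O)OC1=CCC(C)(C)[C@H]2CC=C(C)[C@@H](CC[C@@H](C)CC(=O)OCc3ccccc3)[C@@]12C | intermediate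
14 | benzyl (3R)-3-methyl-5-[(1R,4aR,8aS)-2,5,5,8a-tetramethyl-7-(morpholin-4-yl)-1,4,4a,5,6,8a-hexahydronaphthalen-1-yl]pentanoate (not isolated) | C1=C(N3CCOCC3)CC(C)(C)[C@H]2CC=C(C)[C@@H](CC[C@@H](C)CC(=O)OCc4ccccc4)[C@@]12C | intermediate
15 | benzyl (3R)-3-methyl-5-[(1R,4aR,8aS)-2,5,5,8a-tetramethyl-7-oxo-1,4,4a,5,6,7,8,8a-octahydronaphthalen-1-yl]pentanoate | O=C1CC(C)(C)[C@H]2CC=C(C)[C@@H](CC[C@@H](C)CC(=O)OCc3ccccc3)[C@@]2(C)C1 | intermediate
16 | (3R)-5-[(1R,4aR,7S,8aS)-7-hydroxy-2,5,5,8a-tetramethyl-1,4,4a,5,6,7,8,8a-octahydronaphthalen-1-yl]-3-methylpentanoic acid | O[C@H]1CC(C)(C)[C@H]2CC=C(C)[C@@H](CC[C@@H](C)CC(=O)O)[C@@]2(C)C1 | intermediate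
17 | angelic anhydride, (2Z)-2-methylbut-2-enoic anhydride | C/C=C(/C)C(=O)OC(=O)/C(C)=C\C | starting material
18 | dilithium alkoxide-carboxylate of 16 (not isolated) | [Li+].[Li+].[O-][C@H]1CC(C)(C)[C@H]2CC=C(C)[C@@H](CC[C@@H](C)CC(=O)[O-])[C@@]2(C)C1 | intermediate
19 | (3R)-3-methyl-5-[(1R,4aR,7S,8aS)-2,5,5,8a-tetramethyl-7-{[(2Z)-2-methylbut-2-enoyl]oxy}-1,4,4a,5,6,7,8,8a-octahydronaphthalen-1-yl]pentanoic acid | C/C=C(/C)C(=O)O[C@H]1CC(C)(C)[C@H]2CC=C(C)[C@@H](CC[C@@H](C)CC(=O)O)[C@@]2(C)C1 | target

**Step count and risks**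
Total step count: 10. Longest linear sequence: 9 (steps 1–4 and 6–10; step 5 is the side branch that makes ring A).

The three steps most likely to fail:

Step 6 (the proposed new Diels–Alder reaction). The enone is trisubstituted and its β-carbon is neopentyl, the diene can oligomerise under strong acid, and endo or facial selectivity may fall short. The fallback sets out from 6 and 10 and comes back at 11, using known chemistry. The two are combined under the classical conditions for 2-alkylcyclohex-2-enones, AlCl3 (1.5 equiv, precomplexed with 10 and the ester) in toluene at 25–40 °C, which are established to give endo, "ortho", cis-fused adducts with acyclic dienes. Without a chiral catalyst the ring forms in both senses, and because the chain centre is already R the two adducts are diastereomers: 11 and benzyl (3R)-3-methyl-5-[(1S,4aS,8aR)-2,5,5,8a-tetramethyl-8-oxo-1,4,4a,5,6,7,8,8a-octahydronaphthalen-1-yl]pentanoate F1. They are separated by preparative chromatography on a chiral stationary phase (the pair behaves as quasi-enantiomers), and 11 goes into step 7; half of the material is lost.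

Step 8 (carbonyl transposition on a triflate flanked by a quaternary carbon). Norbornene insertion or the C–H palladation may be too slow, giving simple reduction of the triflate. The fallback sets out from 13 and comes back at 16, so it also replaces step 9. The triflate is reduced with Pd(OAc)2/PPh3, HCO2H and Bu3N in DMF at 60 °C to benzyl (3R)-3-methyl-5-[(1R,4aR,8aS)-2,5,5,8a-tetramethyl-1,4,4a,5,6,8a-hexahydronaphthalen-1-yl]pentanoate F2. Hydroboration of the disubstituted C7=C8 alkene with 9-BBN (THF, 60 °C) puts boron on C7, away from the quaternary C8a and on the face opposite the C8a and axial C5 methyls, while the trisubstituted ring alkene is left alone; this gives benzyl (3R)-5-[(1R,4aR,7S,8aS)-7-(9-borabicyclo[3.3.1]nonan-9-yl)-2,5,5,8a-tetramethyl-1,4,4a,5,6,7,8,8a-octahydronaphthalen-1-yl]-3-methylpentanoate F3 (not isolated). Oxidation with NaBO3 in THF/H2O gives benzyl (3R)-5-[(1R,4aR,7S,8aS)-7-hydroxy-2,5,5,8a-tetramethyl-1,4,4a,5,6,7,8,8a-octahydronaphthalen-1-yl]-3-methylpentanoate F4 with retention, and LiOH in THF/H2O then gives 16.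

Step 10 (acylation of a hydroxy acid with a geometry-sensitive acyl group). The carboxylate may compete for the anhydride (mixed anhydride, then intermolecular ester), or part of the angelate may isomerise to the tiglate. The fallback sets out from 16 and comes back at 19. The carboxylate is alkylated with allyl bromide and K2CO3 in DMF to prop-2-enyl (3R)-5-[(1R,4aR,7S,8aS)-7-hydroxy-2,5,5,8a-tetramethyl-1,4,4a,5,6,7,8,8a-octahydronaphthalen-1-yl]-3-methylpentanoate F5. The alcohol, now the only acidic site, is acylated with 17 and LiN(SiMe3)2 in THF at −78 °C to prop-2-enyl (3R)-3-methyl-5-[(1R,4aR,7S,8aS)-2,5,5,8a-tetramethyl-7-{[(2Z)-2-methylbut-2-enoyl]oxy}-1,4,4a,5,6,7,8,8a-octahydronaphthalen-1-yl]pentanoate F6. The allyl group is removed with Pd(PPh3)4 and morpholine in THF at rt, conditions that leave the angelate and the ring alkene untouched, to give 19.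

**Further compounds**
F1 | step 6 | benzyl (3R)-3-methyl-5-[(1S,4aS,8aR)-2,5,5,8a-tetramethyl-8-oxo-1,4,4a,5,6,7,8,8a-octahydronaphthalen-1-yl]pentanoate | O=C1CCC(C)(C)[C@@H]2CC=C(C)[C@H](CC[C@@H](C)CC(=O)OCc3ccccc3)[C@]12C
F2 | step 8 | benzyl (3R)-3-methyl-5-[(1R,4aR,8aS)-2,5,5,8a-tetramethyl-1,4,4a,5,6,8a-hexahydronaphthalen-1-yl]pentanoate | C1=CCC(C)(C)[C@H]2CC=C(C)[C@@H](CC[C@@H](C)CC(=O)OCc3ccccc3)[C@@]12C
F3 | step 8 | benzyl (3R)-5-[(1R,4aR,7S,8aS)-7-(9-borabicyclo[3.3.1]nonan-9-yl)-2,5,5,8a-tetramethyl-1,4,4a,5,6,7,8,8a-octahydronaphthalen-1-yl]-3-methylpentanoate | C1CCC2CCCC1B2[C@H]1CC(C)(C)[C@H]2CC=C(C)[C@@H](CC[C@@H](C)CC(=O)OCc3ccccc3)[C@@]2(C)C1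
F4 | step 8 | benzyl (3R)-5-[(1R,4aR,7S,8aS)-7-hydroxy-2,5,5,8a-tetramethyl-1,4,4a,5,6,7,8,8a-octahydronaphthalen-1-yl]-3-methylpentanoate | O[C@H]1CC(C)(C)[C@H]2CC=C(C)[C@@H](CC[C@@H](C)CC(=O)OCc3ccccc3)[C@@]2(C)C1
F5 | step 10 | prop-2-enyl (3R)-5-[(1R,4aR,7S,8aS)-7-hydroxy-2,5,5,8a-tetramethyl-1,4,4a,5,6,7,8,8a-octahydronaphthalen-1-yl]-3-methylpentanoate | O[C@H]1CC(C)(C)[C@H]2CC=C(C)[C@@H](CC[C@@H](C)CC(=O)OCC=C)[C@@]2(C)C1
F6 | step 10 | prop-2-enyl (3R)-3-methyl-5-[(1R,4aR,7S,8aS)-2,5,5,8a-tetramethyl-7-{[(2Z)-2-methylbut-2-enoyl]oxy}-1,4,4a,5,6,7,8,8a-octahydronaphthalen-1-yl]pentanoate | C/C=C(/C)C(=O)O[C@H]1CC(C)(C)[C@H]2CC=C(C)[C@@H](CC[C@@H](C)CC(=O)OCC=C)[C@@]2(C)C1
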